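The easiest step to start from is X → Q, which needs no partner: by it alone, X halves every 10.0 s. Four flasks take the same charges by different routes.

| flask | L | X | time | remark |
|---|---|---|---|---|
| oak | 0.50 mM (in portions, 2, over 20 s) | 0.450 mM | 30 s | first portion at the start, last at 20 s |
| larch | 0.50 mM (fed, over 20 s) | 0.450 mM | 30 s | all else is in the flask from the start; the feed brings no volume worth counting |
| birch | 0.50 mM | 0.450 mM (fed, over 20 s) | 30 s | all else is in the flask from the start; the feed brings no volume worth counting |
| ash | 0.50 mM | 0.450 mM | 30 s | everything together at the start |

    L + X → L.X (k1 = 160 /M/s)
    L + X → Z, rate k2*[L] as long as [X] is above zero (k2 = 0.0078 /s)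
    2 L → L2 (k3 = 370 /M/s)
    X + L.X ⇌ X.L.X, settled at all times (K4 = 2600 /M)
    X → Q (k5 = 0.069 /s)

- percentages count the L that a species holds: one L2 counts as two
- L.X is meant together with its X.L.X
- where a step has two of a species, its rate is k times that concentration squared, and two are used at each turn
- run time (oak): 30 s

* the best flask by share of L.X in L.X plus Z; "all alike" if 1.5 percentage points covers them all (oak / larch / birch / ash / all alike)
* share of L.X in L.X plus Z at the end, oak
* share of L.X in L.X plus Z at the end, larch
* share of L.X in L.X plus Z at the end, birch
* share of L.X in L.X plus Z at the end, ash

The reckoning here starts from the fork in the path of L. The link step runs at its constant times [L][X] and the ring step at its constant times [L], so [L] cancels from their ratio, and this selectivity factor follows [X]. The even point is the free [X] at which links and rings form equally fast, the ring constant over the link constant: 0.0487 mM. At any moment the link share of what is forming is [X] over [X] plus the even point, which for the full charge of X is 90.2%.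

What counts, then, is the [X] that L meets. In ash, L pairs into L2 faster than it forms links at the start, with a first half-life of 2.70 s, shorter than that of X. By pairing alone, each later half takes twice as long, so [L] is down to a quarter after 3 such half-lives, at 8.11 s. Taking [X] at that moment as typical and counting the loss to Q and nothing else, the reckoning puts ash at 0.257 mM, which gives 84.1%.

The other flasks are reckoned by the same measure. Larch's L enters on average at 10.0 s, when decay by this count has left 0.226 mM. Birch has received 0.182 mM by 8.11 s, before any loss. Oak's first portion, at half the strength, takes 16.2 s to fall to a quarter by the same count, and decay by then leaves 0.147 mM. Ash's figure is higher than these, so the reckoning names ash as best, and it goes no further: it does not rank the others.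

The forecast gives 77% for oak, 74% for larch, 65% for birch and 82% for ash, a little below the figure reckoned here. It also picks ash, holding that the share is highest “when L meets X early and at full strength”.

The simulation gives 77.0% for oak, 73.1% for larch, 65.1% for birch and 82.4% for ash, so ash is best and the forecast stands within tolerance. In ash at 7.21 s, X goes to Q 4.0 times as fast as it goes into links. At 30.0 s, free [X] in ash stands at 0.0371 mM, below the even point, which means rings are then forming faster than links.

A neighbour flask is like ash but holds 0.27 mM of X, with the same L and so the same 8.11 s. There the same count leaves 0.154 mM, and the even point gives 76.0%. The simulation gives 73.0% for that neighbour flask.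

(Its constants are invented; no experiment stands behind them.)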